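**Strategy.** Everything rests on disconnecting the aryl ketone bond C4–C4a of ring C in the 5,7-dihydroxyflavanone unit (unit 2), and with it the same bond of the 7-methoxy unit (unit 1). One operation, a twofold intramolecular Friedel–Crafts acylation, closes both pyranone rings. It exploits the strongly nucleophilic carbon C4a of each ring A, flanked by O1 and the 5-oxygen and para to the 7-oxygen, and the local symmetry of the 3,5-dioxygenated aryl ethers, whose two ortho carbons are equivalent. The precursor is an open-chain diaryl ether bearing two (S)-3-aryl-3-aryloxypropanoic acid arms, built by catalytic asymmetric acetate aldol additions and Mitsunobu inversions; symmetrical dimethoxy and dibenzyloxy phenols encode the final oxygenation pattern.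

Key step: step 7

Remark: the (R,R)-antipode of the bisphosphoramide Lewis base (two N,N'-dimethyl-1,1'-binaphthyl-2,2'-diamine phosphoramide units joined by an N-methyl-(CH2)5-N-methyl tether) is taken to direct Re-face addition. If MTPA ester analysis of the first adduct shows the (S)-carbinol, the (S,S)-antipode is used in steps 1 and 4 and nothing else changes.

**Step 1**
Reactants: 1 4-(4,4,5,5-tetramethyl-1,3,2-dioxaborolan-2-yl)benzaldehyde; 2 tert-butyl[(1-methoxyethenyl)oxy]dimethylsilane
Product: 4 methyl (R)-3-hydroxy-3-[4-(4,4,5,5-tetramethyl-1,3,2-dioxaborolan-2-yl)phenyl]propanoate, via trichlorosilyl ether 3 (not isolated)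
Conditions: SiCl4 (1.2 equiv), (R,R)-bisphosphoramide (2 mol%), CH2Cl2, −78 °C; then sat. aq. NaHCO3, 0 °C
Reagents that add atoms: none
Why: Mukaiyama aldol addition in which the chiral Lewis base ionises SiCl4 to a cationic trichlorosilyl Lewis acid that binds only the aldehyde, so the ketene acetal should add through an open transition state to the Re face under catalyst control and set the (R)-carbinol, the pinacol boronate being inert.

**Step 2**
Reactants: 4 methyl (R)-3-hydroxy-3-[4-(pinacolboryl)phenyl]propanoate; 5 3,5-bis(benzyloxy)phenol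
Product: 6 methyl (S)-3-[3,5-bis(benzyloxy)phenoxy]-3-[4-(4,4,5,5-tetramethyl-1,3,2-dioxaborolan-2-yl)phenyl]propanoate
Conditions: PPh3 (1.5 equiv), DIAD (1.5 equiv), toluene, 0 °C → rt
Reagents that add atoms: none
Why: Mitsunobu etherification, in which the phenoxide displaces the alkoxyphosphonium group in an SN2 step with inversion, so the (R)-alcohol should give the (S)-aryl ether; the electron-poor boryl-substituted ring disfavours ionisation.

**Step 3**
Reactants: 6 aryl boronate; 7 4-(benzyloxy)-3-hydroxybenzaldehyde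
Product: 8 methyl (S)-3-{4-[2-(benzyloxy)-5-formylphenoxy]phenyl}-3-[3,5-bis(benzyloxy)phenoxy]propanoate
Conditions: Cu(OAc)2 (2.0 equiv), pyridine (5 equiv), B(OH)3 (2 equiv), 4 Å MS, MeCN, dry air, 50 °C
Reagents that add atoms: none
Why: Chan–Lam coupling, in which the aryl group passes from boron to divalent copper and C–O reductive elimination from trivalent copper forms the diaryl ether without strong base, so the β-aryloxy ester and its stereocenter should be untouched; boric acid traps the pinacol.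

**Step 4**
Reactants: 8 diaryl ether aldehyde; 2 tert-butyl[(1-methoxyethenyl)oxy]dimethylsilane
Product: 10 methyl (R)-3-[4-(benzyloxy)-3-{4-[(S)-1-[3,5-bis(benzyloxy)phenoxy]-3-methoxy-3-oxopropyl]phenoxy}phenyl]-3-hydroxypropanoate, via trichlorosilyl ether 9 (not isolated)
Conditions: SiCl4 (1.5 equiv), (R,R)-bisphosphoramide (5 mol%), CH2Cl2, −78 °C; then sat. aq. NaHCO3, 0 °C
Reagents that add atoms: none
Why: the same catalyst-controlled Mukaiyama aldol addition, chemoselective for the aldehyde over the ester, should set the second (R)-carbinol by Re-face attack; the remote stereocenter has no influence.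

**Step 5**
Reactants: 10 (R)-alcohol; 11 3,5-dimethoxyphenol
Product: 12 methyl (S)-3-[4-(benzyloxy)-3-{4-[(S)-1-[3,5-bis(benzyloxy)phenoxy]-3-methoxy-3-oxopropyl]phenoxy}phenyl]-3-(3,5-dimethoxyphenoxy)propanoate
Conditions: PPh3 (1.5 equiv), DIAD (1.5 equiv, slow addition), toluene, −20 → 0 °C
Reagents that add atoms: none
Why: Mitsunobu etherification with SN2 inversion should turn the (R)-carbinol into the (S)-aryl ether; low temperature and a non-polar solvent are chosen to keep the displacement concerted at this para-benzyloxy-substituted benzylic carbon.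

**Step 6**
Reactants: 12 bis(methyl ester)
Product: 13 (S)-3-[4-(benzyloxy)-3-{4-[(S)-1-[3,5-bis(benzyloxy)phenoxy]-2-carboxyethyl]phenoxy}phenyl]-3-(3,5-dimethoxyphenoxy)propanoic acid
Conditions: LiOH·H2O (4 equiv), THF/H2O 3:1, 0 °C → rt; then 0.5 M HCl to pH 3, 0 °C
Reagents that add atoms: lithium hydroxide, [Li+].[OH-]
Why: ester saponification by acyl–oxygen cleavage; both stereocenters are β to the carbonyl and cannot epimerise by enolisation, and the low temperature limits E1cB loss of phenoxide.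

**Step 7**
Reactants: 13 bis(carboxylic acid)
Product: 15 (2S)-2-[4-(benzyloxy)-3-{4-[(2S)-5,7-bis(benzyloxy)-4-oxochroman-2-yl]phenoxy}phenyl]-5,7-dimethoxychroman-4-one, via bis(trifluoroacetic) mixed anhydride 14 (not isolated)
Conditions: TFAA (6 equiv), CH2Cl2 (5 mM), 0 °C → rt; then sat. aq. NaHCO3
Reagents that add atoms: none
Why: TFAA converts each carboxyl group into a mixed trifluoroacetic anhydride, which ionises to an acylium ion that attacks the ortho carbon of its own 3,5-dioxygenated aryl ether (the future C4a, activated by O1, the 5-oxygen and the 7-oxygen) and rearomatises by proton loss. This is an intramolecular Friedel–Crafts acylation, the established way from 3-aryloxypropanoic acids to chroman-4-ones. Each pyranone ring C closes in the 6-exo-trig mode (arene carbon onto the exocyclic acyl C=O), forming the C4–C4a bonds of unit 2 and unit 1 in the same operation. No stereocenter is created; C2 of each unit is carried through because it is not enolisable and the closure needs no base. Regioselectivity is secured by the symmetry of both aryl ethers (the two ortho carbons are identical and the para carbon cannot be reached). Chemoselectivity over the B rings follows from the far higher nucleophilicity of the tri-oxygenated rings and six- over five-membered ring closure, and high dilution suppresses intermolecular acylation.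

**Step 8**
Reactants: 15 protected bis-flavanone
Product: 16 7-O-methyltetrahydroochnaflavone
Conditions: BCl3 (12 equiv, 1 M in CH2Cl2), C6HMe5 (9 equiv), CH2Cl2, −78 → 0 °C; then MeOH, H2O
Reagents that add atoms: none
Why: Lewis-acid ether cleavage, in which BCl3 removes the three benzyl groups (benzyl cations trapped by pentamethylbenzene, which prevents C-benzylation of the rings A) and, through a six-membered boron chelate with the C4 carbonyl, the peri 5-methyl ether of unit 1, while the non-chelated 7-methyl ether should remain.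

**Compound list**
1 | 4-(4,4,5,5-tetramethyl-1,3,2-dioxaborolan-2-yl)benzaldehyde | O=Cc1ccc(cc1)B1OC(C)(C)C(C)(C)O1 | starting material
2 | tert-butyl[(1-methoxyethenyl)oxy]dimethylsilane | C=C(OC)O[Si](C)(C)C(C)(C)C | starting material
3 | methyl (R)-3-[4-(pinacolboryl)phenyl]-3-(trichlorosilyloxy)propanoate | COC(=O)C[C@@H](O[Si](Cl)(Cl)Cl)c1ccc(cc1)B1OC(C)(C)C(C)(C)O1 | intermediate
4 | methyl (R)-3-hydroxy-3-[4-(4,4,5,5-tetramethyl-1,3,2-dioxaborolan-2-yl)phenyl]propanoate | COC(=O)C[C@@H](O)c1ccc(cc1)B1OC(C)(C)C(C)(C)O1 | intermediate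
5 | 3,5-bis(benzyloxy)phenol | Oc1cc(OCc2ccccc2)cc(OCc2ccccc2)c1 | starting material
6 | methyl (S)-3-[3,5-bis(benzyloxy)phenoxy]-3-[4-(4,4,5,5-tetramethyl-1,3,2-dioxaborolan-2-yl)phenyl]propanoate | COC(=O)C[C@H](Oc1cc(OCc2ccccc2)cc(OCc2ccccc2)c1)c1ccc(cc1)B1OC(C)(C)C(C)(C)O1 | intermediate
7 | 4-(benzyloxy)-3-hydroxybenzaldehyde | O=Cc1ccc(OCc2ccccc2)c(O)c1 | starting material
8 | methyl (S)-3-{4-[2-(benzyloxy)-5-formylphenoxy]phenyl}-3-[3,5-bis(benzyloxy)phenoxy]propanoate | COC(=O)C[C@H](Oc1cc(OCc2ccccc2)cc(OCc2ccccc2)c1)c1ccc(Oc2cc(C=O)ccc2OCc2ccccc2)cc1 | intermediate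
9 | trichlorosilyl ether of alcohol 10 | COC(=O)C[C@H](Oc1cc(OCc2ccccc2)cc(OCc2ccccc2)c1)c1ccc(Oc2cc([C@H](O[Si](Cl)(Cl)Cl)CC(=O)OC)ccc2OCc2ccccc2)cc1 | intermediate
10 | methyl (R)-3-[4-(benzyloxy)-3-{4-[(S)-1-[3,5-bis(benzyloxy)phenoxy]-3-methoxy-3-oxopropyl]phenoxy}phenyl]-3-hydroxypropanoate | COC(=O)C[C@H](Oc1cc(OCc2ccccc2)cc(OCc2ccccc2)c1)c1ccc(Oc2cc([C@H](O)CC(=O)OC)ccc2OCc2ccccc2)cc1 | intermediate
11 | 3,5-dimethoxyphenol | COc1cc(O)cc(OC)c1 | starting material
12 | methyl (S)-3-[4-(benzyloxy)-3-{4-[(S)-1-[3,5-bis(benzyloxy)phenoxy]-3-methoxy-3-oxopropyl]phenoxy}phenyl]-3-(3,5-dimethoxyphenoxy)propanoate | COC(=O)C[C@H](Oc1cc(OCc2ccccc2)cc(OCc2ccccc2)c1)c1ccc(Oc2cc([C@@H](Oc3cc(OC)cc(OC)c3)CC(=O)OC)ccc2OCc2ccccc2)cc1 | intermediate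
13 | (S)-3-[4-(benzyloxy)-3-{4-[(S)-1-[3,5-bis(benzyloxy)phenoxy]-2-carboxyethyl]phenoxy}phenyl]-3-(3,5-dimethoxyphenoxy)propanoic acid | OC(=O)C[C@H](Oc1cc(OCc2ccccc2)cc(OCc2ccccc2)c1)c1ccc(Oc2cc([C@@H](Oc3cc(OC)cc(OC)c3)CC(=O)O)ccc2OCc2ccccc2)cc1 | intermediate
14 | bis(trifluoroacetic) mixed anhydride of diacid 13 | FC(F)(F)C(=O)OC(=O)C[C@H](Oc1cc(OCc2ccccc2)cc(OCc2ccccc2)c1)c1ccc(Oc2cc([C@@H](Oc3cc(OC)cc(OC)c3)CC(=O)OC(=O)C(F)(F)F)ccc2OCc2ccccc2)cc1 | intermediate
15 | (2S)-2-[4-(benzyloxy)-3-{4-[(2S)-5,7-bis(benzyloxy)-4-oxochroman-2-yl]phenoxy}phenyl]-5,7-dimethoxychroman-4-one | COc1cc(OC)c2c(c1)O[C@H](c1ccc(OCc3ccccc3)c(Oc3ccc([C@@H]4CC(=O)c5c(OCc6ccccc6)cc(OCc6ccccc6)cc5O4)cc3)c1)CC2=O | intermediate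
16 | 7-O-methyltetrahydroochnaflavone, (2S)-5-hydroxy-2-[4-hydroxy-3-{4-[(2S)-5,7-dihydroxy-4-oxochroman-2-yl]phenoxy}phenyl]-7-methoxychroman-4-one | COc1cc(O)c2c(c1)O[C@H](c1ccc(O)c(Oc3ccc([C@@H]4CC(=O)c5c(O)cc(O)cc5O4)cc3)c1)CC2=O | target

**Total step count:** 8. **Longest linear sequence:** 8 steps (from compound 1).

**Steps most likely to fail**

Step 7 (twofold ring closure). The trifluoroacetic acid set free may ionise the benzylic C–O bond of unit 1, which is assisted by the para-benzyloxy group, leading to elimination or loss of configuration. A slow second closure may also leave time for intermolecular acylation or trifluoroacetyl transfer to the free ring. The fallback sets out from diacid 13 and comes back at 15. Coupling with dimethylamine (EDC·HCl, HOBt, Me2NH·HCl, iPr2NEt, CH2Cl2) should give the bis(N,N-dimethylamide) F1. Electrophilic amide activation (Tf2O, 2-fluoropyridine, CH2Cl2, −78 → 0 °C) then generates keteniminium ions in a buffered, aprotic medium. These should close onto the same ortho carbons in an intramolecular Vilsmeier–Haack-type acylation to give the bis(4-dimethylamino-2H-chromene) F2, which is not isolated. Hydrolysis with aqueous NaOAc/AcOH in THF should deliver 15.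

Step 5 (second Mitsunobu etherification). The alkoxyphosphonium intermediate may ionise at the para-benzyloxy-stabilised benzylic carbon, eroding the inversion and diverting material to the cinnamate by elimination. The fallback sets out from boronate 6 and comes back at 15; it sets C2 of unit 1 by conjugate addition instead of substitution.
- Chan–Lam coupling of 6 with commercial 2-(benzyloxy)-5-bromophenol (conditions of step 3) should give the bromo diaryl ether F3.
- Miyaura-type borylation (B2(OH)4, Pd(OAc)2, XPhos, KOAc, MeOH, 60 °C) should give the arylboronic acid F4.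
- Asymmetric 1,4-addition to commercial 5,7-dimethoxy-4H-chromen-4-one under divalent palladium catalysis (Pd(OCOCF3)2, 4-tert-butyl-2-(pyridin-2-yl)-4,5-dihydrooxazole in the antipode that gives the (2S)-flavanone, NH4PF6, H2O, ClCH2CH2Cl, 60 °C) should give the mono-flavanone ester F5.
- Neutral ester cleavage (Me3SnOH, ClCH2CH2Cl, 70 °C) should give the mono-flavanone acid F6.
- A single Friedel–Crafts closure of ring C of unit 2 (TFAA, CH2Cl2, 0 °C) should then give 15.

Step 3 (Chan–Lam coupling). Transfer of the aryl group from the pinacol boronate to divalent copper may be sluggish, so that protodeboronation and oxidative consumption of the phenol take over. The fallback sets out from 6 and comes back at 8. Bromodeboronation (CuBr2, MeOH/H2O, 80 °C) should give the aryl bromide F7. C–O cross-coupling of F7 with phenol 7 (Pd(OAc)2, tBuXPhos, K3PO4, toluene, 100 °C), which proceeds through zerovalent palladium, should then give 8.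

**Further compounds**
F1 | step 7 | (S)-3-[4-(benzyloxy)-3-{4-[(S)-1-[3,5-bis(benzyloxy)phenoxy]-3-(dimethylamino)-3-oxopropyl]phenoxy}phenyl]-3-(3,5-dimethoxyphenoxy)-N,N-dimethylpropanamide | CN(C)C(=O)C[C@H](Oc1cc(OCc2ccccc2)cc(OCc2ccccc2)c1)c1ccc(Oc2cc([C@@H](Oc3cc(OC)cc(OC)c3)CC(=O)N(C)C)ccc2OCc2ccccc2)cc1
F2 | step 7 | (2S)-2-[4-(benzyloxy)-3-{4-[(2S)-5,7-bis(benzyloxy)-4-(dimethylamino)-2H-chromen-2-yl]phenoxy}phenyl]-5,7-dimethoxy-N,N-dimethyl-2H-chromen-4-amine | COc1cc(OC)c2c(c1)O[C@H](c1ccc(OCc3ccccc3)c(Oc3ccc([C@@H]4C=C(N(C)C)c5c(OCc6ccccc6)cc(OCc6ccccc6)cc5O4)cc3)c1)C=C2N(C)C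
F3 | step 5 | methyl (S)-3-{4-[2-(benzyloxy)-5-bromophenoxy]phenyl}-3-[3,5-bis(benzyloxy)phenoxy]propanoate | COC(=O)C[C@H](Oc1cc(OCc2ccccc2)cc(OCc2ccccc2)c1)c1ccc(Oc2cc(Br)ccc2OCc2ccccc2)cc1
F4 | step 5 | [4-(benzyloxy)-3-{4-[(S)-1-[3,5-bis(benzyloxy)phenoxy]-3-methoxy-3-oxopropyl]phenoxy}phenyl]boronic acid | COC(=O)C[C@H](Oc1cc(OCc2ccccc2)cc(OCc2ccccc2)c1)c1ccc(Oc2cc(B(O)O)ccc2OCc2ccccc2)cc1
F5 | step 5 | methyl (S)-3-[3,5-bis(benzyloxy)phenoxy]-3-(4-{2-(benzyloxy)-5-[(2S)-5,7-dimethoxy-4-oxochroman-2-yl]phenoxy}phenyl)propanoate | COC(=O)C[C@H](Oc1cc(OCc2ccccc2)cc(OCc2ccccc2)c1)c1ccc(Oc2cc([C@@H]3CC(=O)c4c(OC)cc(OC)cc4O3)ccc2OCc2ccccc2)cc1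
F6 | step 5 | (S)-3-[3,5-bis(benzyloxy)phenoxy]-3-(4-{2-(benzyloxy)-5-[(2S)-5,7-dimethoxy-4-oxochroman-2-yl]phenoxy}phenyl)propanoic acid | OC(=O)C[C@H](Oc1cc(OCc2ccccc2)cc(OCc2ccccc2)c1)c1ccc(Oc2cc([C@@H]3CC(=O)c4c(OC)cc(OC)cc4O3)ccc2OCc2ccccc2)cc1
F7 | step 3 | methyl (S)-3-[3,5-bis(benzyloxy)phenoxy]-3-(4-bromophenyl)propanoate | COC(=O)C[C@H](Oc1cc(OCc2ccccc2)cc(OCc2ccccc2)c1)c1ccc(Br)cc1
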